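**Retrosynthetic overview**
1. Last bonds: the primary oleate (O-acylation) and the oxirane C–O bond (SN2 closure of a secondary mesylate by the neighbouring tertiary OH, with inversion), both from an indole tetraol.
2. Indole: Fischer indolization of an N-aryl benzophenone hydrazone with a chiral γ-lactol (masked 4-hydroxy-aldehyde); the [3,3]-sigmatropic shift of the ene-hydrazine makes the C3–C3a bond, and the para substituent fixes C5.
3. Lactol: from L-glutamic-acid-derived (S)-5-(hydroxymethyl)butyrolactone; its stereocentre directs a trans α-hydroxymethylation (sets the side-chain centre), MeMgBr opens the lactone to the CMe2OH group, and glycol cleavage then excises the directing carbinol carbon.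
4. Aryl part: L-serine-derived methyl (R)-glycidate, opened at C3 by an aryl cuprate, then MeMgBr and Pd N-arylation of benzophenone hydrazone.
5. Ring order: pyrrole ring of the indole first (step 8), oxirane last (step 10).

Assumption: the lactol made in step 4 is an equilibrating mixture of anomers (and of the isomeric lactol closed through the primary OH); all forms react as the open-chain aldehyde in step 8, so it is drawn as one lactol with the anomeric centre undefined.

**Route**

Step 1
Reactants: 1 (S)-5-(hydroxymethyl)dihydrofuran-2(3H)-one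
Product: 2 (S)-5-[(trityloxy)methyl]dihydrofuran-2(3H)-one
Conditions: TrCl (1.1 equiv), pyridine, DMAP (cat.), CH2Cl2, rt
Reagents that add atoms: trityl chloride, ClC(c1ccccc1)(c1ccccc1)c1ccccc1
Why: SN1-type tritylation of the primary alcohol installs the bulky group that will shield one face of the lactone enolate.

Step 2
Reactants: 2 (S)-5-[(trityloxy)methyl]dihydrofuran-2(3H)-one
Product: 4 (3S,5S)-3-(hydroxymethyl)-5-[(trityloxy)methyl]dihydrofuran-2(3H)-one, via lithium enolate 3 (not isolated)
Conditions: LDA (1.1 equiv), THF, −78 °C; CH2O (g, from cracked paraformaldehyde), −78 → −40 °C; AcOH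
Reagents that add atoms: formaldehyde, C=O
Why: Aldol hydroxymethylation of the lactone enolate; the C5 trityloxymethyl group blocks the cis face, so formaldehyde adds trans (1,3-induction) and sets the new centre as 3S.

Step 3
Reactants: 4 (3S,5S)-3-(hydroxymethyl)-5-[(trityloxy)methyl]dihydrofuran-2(3H)-one
Product: 6 (3S,5S)-3-(hydroxymethyl)-2-methyl-6-(trityloxy)hexane-2,5-diol, via methyl ketone 5 (not isolated)
Conditions: MeMgBr (5 equiv), THF, −20 °C → rt; aq. work-up
Reagents that add atoms: methylmagnesium bromide, C[Mg]Br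
Why: Double Grignard addition opens the lactone to the CMe2OH group; the intermediate ketone is trapped faster than it enolises, so C3 is not epimerised.

Step 4
Reactants: 6 (3S,5S)-3-(hydroxymethyl)-2-methyl-6-(trityloxy)hexane-2,5-diol
Product: 8 (4S)-4-(hydroxymethyl)-5,5-dimethyloxolan-2-ol, via tetraol 7 (not isolated)
Conditions: AcOH–H2O 4:1, 45 °C; then NaIO4 (1.2 equiv), H2O–THF, 0 °C → rt
Reagents that add atoms: none
Why: Acid solvolysis of the trityl ether, then Malaprade cleavage of the only vicinal diol, gives the 4-hydroxy-aldehyde as its lactol; the directing carbinol carbon becomes the aldehyde carbon and the 4S centre is untouched.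

Step 5
Reactants: 9 1-bromo-4-iodobenzene; 10 methyl (2R)-oxirane-2-carboxylate (methyl (R)-glycidate)
Product: 12 methyl (2R)-3-(4-bromophenyl)-2-hydroxypropanoate, via 4-bromophenylmagnesium chloride 11 (not isolated)
Conditions: i-PrMgCl·LiCl (1.0 equiv), THF, −20 °C; then CuI (10 mol %), 10 (0.85 equiv), −40 → −20 °C; aq. work-up
Reagents that add atoms: none
Why: Selective I/Mg exchange, then Cu-catalysed SN2 opening of the glycidate at the terminal CH2, leaves the C2 stereocentre (R) untouched.

Step 6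
Reactants: 12 methyl (2R)-3-(4-bromophenyl)-2-hydroxypropanoate
Product: 14 (2R)-1-(4-bromophenyl)-3-methylbutane-2,3-diol, via hydroxy ketone 13 (not isolated)
Conditions: MeMgBr (3.5 equiv), THF, 0 °C → rt; aq. work-up
Reagents that add atoms: methylmagnesium bromide, C[Mg]Br
Why: Double Grignard addition to the ester; the α-centre is protected from enolisation as its magnesium alkoxide, and the aryl bromide is inert.

Step 7
Reactants: 14 (2R)-1-(4-bromophenyl)-3-methylbutane-2,3-diol; 15 benzophenone hydrazone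
Product: 16 (2R)-1-{4-[2-(diphenylmethylidene)hydrazinyl]phenyl}-3-methylbutane-2,3-diol
Conditions: Pd(OAc)2 (2 mol %), Xantphos (3 mol %), Cs2CO3 (1.5 equiv), toluene, 100 °C
Reagents that add atoms: none
Why: Buchwald–Hartwig N-arylation of benzophenone hydrazone (achiral ligand) gives a stable arylhydrazine surrogate; the free diol is tolerated with carbonate base.

Step 8
Reactants: 16 (2R)-1-{4-[2-(diphenylmethylidene)hydrazinyl]phenyl}-3-methylbutane-2,3-diol; 8 (4S)-4-(hydroxymethyl)-5,5-dimethyloxolan-2-ol (1.3 equiv)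
Product: 19 (2R)-1-{3-[(2S)-1,3-dihydroxy-3-methylbutan-2-yl]-1H-indol-5-yl}-3-methylbutane-2,3-diol, via free arylhydrazine 17 (not isolated), via aldehyde arylhydrazone 18 (not isolated)
Conditions: TsOH·H2O (2 equiv), EtOH, 78 °C
Reagents that add atoms: none
Why: Fischer indole synthesis (benzophenone-hydrazone exchange variant): the ene-hydrazine of 18 undergoes the [3,3]-sigmatropic shift that forms C3–C3a, then cyclises and loses NH3; the para substituent allows only the 5-substituted indole, and the side-chain centre is not part of the ene-hydrazine, so it is retained.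

Step 9
Reactants: 19 (2R)-1-{3-[(2S)-1,3-dihydroxy-3-methylbutan-2-yl]-1H-indol-5-yl}-3-methylbutane-2,3-diol; 20 oleoyl chloride ((9Z)-octadec-9-enoyl chloride, 1.05 equiv)
Product: 21 (2S)-2-{5-[(2R)-2,3-dihydroxy-3-methylbutyl]-1H-indol-3-yl}-3-hydroxy-3-methylbutyl (9Z)-octadec-9-enoate
Conditions: 2,4,6-collidine (2 equiv), CH2Cl2, −78 → −20 °C
Reagents that add atoms: none
Why: Kinetically selective O-acylation of the only primary alcohol; the secondary OH is flanked by CMe2OH and the benzylic CH2, and the tertiary OH groups and the indole N–H do not react with an acyl chloride and a weak base at low temperature.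

Step 10
Reactants: 21 (2S)-2-{5-[(2R)-2,3-dihydroxy-3-methylbutyl]-1H-indol-3-yl}-3-hydroxy-3-methylbutyl (9Z)-octadec-9-enoate
Product: 23 (2S)-2-(5-{[(2S)-3,3-dimethyloxiran-2-yl]methyl}-1H-indol-3-yl)-3-hydroxy-3-methylbutyl (9Z)-octadec-9-enoate, via secondary mesylate 22 (not isolated)
Conditions: MsCl (1.2 equiv), Et3N (2.5 equiv), CH2Cl2, −20 °C; then DBU (3 equiv), 0 °C → rt
Reagents that add atoms: none
Why: Only the secondary OH is mesylated; intramolecular Williamson closure by the adjacent tertiary OH (3-exo-tet SN2) inverts the (R)-carbinol to the (S)-oxirane, and the non-nucleophilic base spares the oleate.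

**Compound list**
1 | (S)-5-(hydroxymethyl)dihydrofuran-2(3H)-one | OC[C@@H]1CCC(=O)O1 | starting material
2 | (S)-5-[(trityloxy)methyl]dihydrofuran-2(3H)-one | O=C1CC[C@@H](COC(c2ccccc2)(c2ccccc2)c2ccccc2)O1 | intermediate
3 | lithium enolate of 2 (lithium (5S)-5-[(trityloxy)methyl]-4,5-dihydrofuran-2-olate) | [Li]OC1=CC[C@@H](COC(c2ccccc2)(c2ccccc2)c2ccccc2)O1 | intermediate
4 | (3S,5S)-3-(hydroxymethyl)-5-[(trityloxy)methyl]dihydrofuran-2(3H)-one | O=C1O[C@H](COC(c2ccccc2)(c2ccccc2)c2ccccc2)C[C@H]1CO | intermediate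
5 | (3S,5S)-5-hydroxy-3-(hydroxymethyl)-6-(trityloxy)hexan-2-one (present as its magnesium alkoxide) | CC(=O)[C@H](CO)C[C@H](O)COC(c1ccccc1)(c1ccccc1)c1ccccc1 | intermediate
6 | (3S,5S)-3-(hydroxymethyl)-2-methyl-6-(trityloxy)hexane-2,5-diol | CC(C)(O)[C@H](CO)C[C@H](O)COC(c1ccccc1)(c1ccccc1)c1ccccc1 | intermediate
7 | (2S,4S)-4-(hydroxymethyl)-5-methylhexane-1,2,5-triol | CC(C)(O)[C@H](CO)C[C@H](O)CO | intermediate
8 | (4S)-4-(hydroxymethyl)-5,5-dimethyloxolan-2-ol (anomer mixture) | OC1C[C@@H](CO)C(C)(C)O1 | intermediate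
9 | 1-bromo-4-iodobenzene | Brc1ccc(I)cc1 | starting material
10 | methyl (2R)-oxirane-2-carboxylate | COC(=O)[C@H]1CO1 | starting material
11 | 4-bromophenylmagnesium chloride | Cl[Mg]c1ccc(Br)cc1 | intermediate
12 | methyl (2R)-3-(4-bromophenyl)-2-hydroxypropanoate | COC(=O)[C@H](O)Cc1ccc(Br)cc1 | intermediate
13 | (3R)-4-(4-bromophenyl)-3-hydroxybutan-2-one (present as its magnesium alkoxide) | CC(=O)[C@H](O)Cc1ccc(Br)cc1 | intermediate
14 | (2R)-1-(4-bromophenyl)-3-methylbutane-2,3-diol | CC(C)(O)[C@H](O)Cc1ccc(Br)cc1 | intermediate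
15 | benzophenone hydrazone | NN=C(c1ccccc1)c1ccccc1 | starting material
16 | (2R)-1-{4-[2-(diphenylmethylidene)hydrazinyl]phenyl}-3-methylbutane-2,3-diol | CC(C)(O)[C@H](O)Cc1ccc(NN=C(c2ccccc2)c2ccccc2)cc1 | intermediate
17 | (2R)-1-(4-hydrazinylphenyl)-3-methylbutane-2,3-diol | CC(C)(O)[C@H](O)Cc1ccc(NN)cc1 | intermediate
18 | (2R)-1-(4-{2-[(3S)-4-hydroxy-3-(hydroxymethyl)-4-methylpentylidene]hydrazinyl}phenyl)-3-methylbutane-2,3-diol | CC(C)(O)[C@H](O)Cc1ccc(NN=CC[C@@H](CO)C(C)(C)O)cc1 | intermediate
19 | (2R)-1-{3-[(2S)-1,3-dihydroxy-3-methylbutan-2-yl]-1H-indol-5-yl}-3-methylbutane-2,3-diol | CC(C)(O)[C@H](O)Cc1ccc2[nH]cc([C@@H](CO)C(C)(C)O)c2c1 | intermediate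
20 | (9Z)-octadec-9-enoyl chloride (oleoyl chloride) | CCCCCCCC/C=C\CCCCCCCC(Cl)=O | starting material
21 | (2S)-2-{5-[(2R)-2,3-dihydroxy-3-methylbutyl]-1H-indol-3-yl}-3-hydroxy-3-methylbutyl (9Z)-octadec-9-enoate | CCCCCCCC/C=C\CCCCCCCC(=O)OC[C@H](c1c[nH]c2ccc(C[C@@H](O)C(C)(C)O)cc12)C(C)(C)O | intermediate
22 | (2S)-3-hydroxy-2-{5-[(2R)-3-hydroxy-2-(methanesulfonyloxy)-3-methylbutyl]-1H-indol-3-yl}-3-methylbutyl (9Z)-octadec-9-enoate | CCCCCCCC/C=C\CCCCCCCC(=O)OC[C@H](c1c[nH]c2ccc(C[C@@H](OS(C)(=O)=O)C(C)(C)O)cc12)C(C)(C)O | intermediate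
23 | (2S)-2-(5-{[(2S)-3,3-dimethyloxiran-2-yl]methyl}-1H-indol-3-yl)-3-hydroxy-3-methylbutyl (9Z)-octadec-9-enoate (CNP0291182.1) | CCCCCCCC/C=C\CCCCCCCC(=O)OC[C@H](c1c[nH]c2ccc(C[C@@H]3OC3(C)C)cc12)C(C)(C)O | target

**Step count and risk**
Total: 10 steps. Longest linear sequence: 7 steps (1, 2, 3, 4, 8, 9, 10); the aryl branch is steps 5–7.

Three steps most likely to fail:

Step 8 (Fischer indolization). Two equivalents of sulfonic acid at reflux may dehydrate the tertiary carbinols, especially the one β to indole C3, and hydrazone exchange with an aldehyde-level partner can give oligomers. The fallback sets out from 14 and uses a discrete hydrazine salt in a self-buffered cyclisation instead of the strong-acid exchange. Pd-catalysed monoarylation of hydrazine hydrate with 14 ([Pd(cinnamyl)Cl]2, Mor-DalPhos, NaOtBu, dioxane, 65 °C), then HCl in ether, gives (2R)-1-(4-hydrazinylphenyl)-3-methylbutane-2,3-diol hydrochloride F1. F1 is heated with lactol 8 in EtOH–H2O at 80 °C with no added acid (Grandberg-type tryptophol conditions; the hydrazinium chloride is the only proton source and the ammonia released buffers the mixture). It passes through hydrazone 18 and comes back to the route at 19.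

Step 2 (hydroxymethylation). Gaseous formaldehyde can oligomerise, add twice or give lower trans selectivity than a bulkier electrophile. The fallback sets out from 2 and alkylates instead of running an aldol. Enolate 3 is treated with benzyl chloromethyl ether at −78 °C to give (3S,5S)-3-[(benzyloxy)methyl]-5-[(trityloxy)methyl]dihydrofuran-2(3H)-one F2, for which trans alkylation is well established. MeMgBr as in step 3 gives (3S,5S)-3-[(benzyloxy)methyl]-2-methyl-6-(trityloxy)hexane-2,5-diol F3. Hydrogenolysis (H2, Pd(OH)2/C, EtOH) removes both the benzyl and the trityl ether and comes back to the route at tetraol 7, which is cleaved with NaIO4 as in step 4.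

Step 9 (selective oleoylation). Primary versus secondary acylation may be incomplete, and the ester then has to survive the basic epoxide closure of step 10. The fallback sets out from 19 and builds the epoxide before the ester. TBSCl and imidazole in DMF at 0 °C give the primary silyl ether (2R)-1-{3-[(2S)-1-(tert-butyldimethylsilyloxy)-3-hydroxy-3-methylbutan-2-yl]-1H-indol-5-yl}-3-methylbutane-2,3-diol F4. MsCl and Et3N give its secondary mesylate F5, which is closed without isolation with K2CO3 in MeOH (no ester present) to the silylated epoxide (2S)-1-(tert-butyldimethylsilyloxy)-2-(5-{[(2S)-3,3-dimethyloxiran-2-yl]methyl}-1H-indol-3-yl)-3-methylbutan-3-ol F6. TBAF in THF frees (2S)-2-(5-{[(2S)-3,3-dimethyloxiran-2-yl]methyl}-1H-indol-3-yl)-3-methylbutane-1,3-diol F7. Its only primary OH is esterified with oleic acid, EDC·HCl and DMAP in CH2Cl2, which comes back to the route at target 23.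

**Further compounds**
F1 | step 8 | (2R)-1-(4-hydrazinylphenyl)-3-methylbutane-2,3-diol hydrochloride | Cl.CC(C)(O)[C@H](O)Cc1ccc(NN)cc1
F2 | step 2 | (3S,5S)-3-[(benzyloxy)methyl]-5-[(trityloxy)methyl]dihydrofuran-2(3H)-one | O=C1O[C@H](COC(c2ccccc2)(c2ccccc2)c2ccccc2)C[C@H]1COCc1ccccc1
F3 | step 2 | (3S,5S)-3-[(benzyloxy)methyl]-2-methyl-6-(trityloxy)hexane-2,5-diol | CC(C)(O)[C@H](COCc1ccccc1)C[C@H](O)COC(c1ccccc1)(c1ccccc1)c1ccccc1
F4 | step 9 | (2R)-1-{3-[(2S)-1-(tert-butyldimethylsilyloxy)-3-hydroxy-3-methylbutan-2-yl]-1H-indol-5-yl}-3-methylbutane-2,3-diol | CC(C)(O)[C@H](O)Cc1ccc2[nH]cc([C@@H](CO[Si](C)(C)C(C)(C)C)C(C)(C)O)c2c1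
F5 | step 9 | secondary mesylate of F4 | CC(C)(O)[C@H](OS(C)(=O)=O)Cc1ccc2[nH]cc([C@@H](CO[Si](C)(C)C(C)(C)C)C(C)(C)O)c2c1
F6 | step 9 | (2S)-1-(tert-butyldimethylsilyloxy)-2-(5-{[(2S)-3,3-dimethyloxiran-2-yl]methyl}-1H-indol-3-yl)-3-methylbutan-3-ol | CC1(C)O[C@H]1Cc1ccc2[nH]cc([C@@H](CO[Si](C)(C)C(C)(C)C)C(C)(C)O)c2c1
F7 | step 9 | (2S)-2-(5-{[(2S)-3,3-dimethyloxiran-2-yl]methyl}-1H-indol-3-yl)-3-methylbutane-1,3-diol | CC1(C)O[C@H]1Cc1ccc2[nH]cc([C@@H](CO)C(C)(C)O)c2c1
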